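Locants used throughout: isoflavone core O1, C2, C3, C4, C4a, C5–C8, C8a (rings A and C); ring B C1'–C6'; pyran ring O1'' (on C4'), C2'' (gem-dimethyl), C3'', C4'' (on C5').

## Analysis of the target

Eriosemaone D is a 5,7-dihydroxyisoflavone in which ring A is fused to the 4-pyranone ring C and C3 carries ring B. Ring B has a free hydroxyl at C2' and a 2,2-dimethyl-2H-pyran fused linearly across C4' (oxygen) and C5' (carbon). The molecule has no stereocentre; the two that appear in the route are transient and vanish when ring B becomes aromatic. The sensitive sites are the C3''=C4'' double bond (acid, hydrogenation, electrophiles), the electrophilic C2 of ring C (opened by hydroxide or alkoxide) and the three phenols, of which 2'-OH lies next to ring C and can close onto C2 under oxidation or onto the ketone of an open-chain precursor under acid. The main difficulty is regiochemical: ring B is a resorcinol, and prenylation, chromenylation and propargyl ether rearrangements normally go to C3', the carbon between the two oxygens, whereas the pyran must be fused at C4'/C5', and the two ring B oxygens must also be told apart. The strategy rests on one feature: ring B carries oxygen on C2' and C4' and carbon on C1' and C5', which is the pattern of a 4,6-disubstituted cyclohexane-1,3-dione. Such a dione can be assembled from a methyl ketone with a prenyl group on its α-methylene and an acrylate with an acetate arm on its α-carbon, so every substituent sits on its final carbon before ring B is an arene.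

## Retrosynthetic reasoning

15 to 14. The C3''=C4'' double bond is removed first. A chromene would not survive the hydrogenolysis or the acidic acylation earlier in the route, whereas the chroman 14 is inert to both. The forward step must abstract hydride from C4'', which is benzylic, para to the 2'-oxygen and ortho to O1''.

14 to 12. Ring C is opened at O1–C2 and C2–C3, taking out C2 as a one-carbon unit at the oxidation level of a formyl group. This leaves the deoxybenzoin 12, in which every other atom of the target skeleton is in place. The forward reaction must functionalise the active methylene (via 13) and let a ring A phenol close the pyranone.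

12 to 11. Four benzyl ethers are added. The 2'-oxygen has to be masked while the ketone is made: free, it would lactonise onto the activated acid, and under acid it could attack the new ketone. Benzyl ethers on ring A make the arene partner a pure carbon nucleophile. All four come off in one neutral hydrogenolysis, which is possible only because there is no alkene at this stage.

11 to 8 and 9. The C4–C4a bond is cut as a Friedel–Crafts acylation. The arene 9 is threefold symmetric, so there is no regiochemical question, and the carboxyl carbon of 8 becomes C4.

8 to 6. The benzyl ether and the free acid are traced back to the phenol methyl ester 6, two routine functional group changes.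

6 to 5. The arene of ring B is traced back to a cyclohexenone by adding two hydrogen atoms across C1'–C6'. Compound 5 is a cyclic vinylogous ester: C2' is a ketone and the C4' oxygen is already the pyran oxygen. The two ring B oxygens are therefore differentiated before the ring is aromatic, and the forward dehydrogenation meets no alkene that it could reduce.

5 to 4. The O1''–C2'' bond is cut, giving the dione 4 with a prenyl group on C5'. Only the oxygen on C4' can reach the tertiary carbon through a six-membered ring, so the linear fusion follows from connectivity. Closing the pyran at the dione stage also removes the prenyl alkene, which would not survive a dehydrogenation catalyst.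

4 to 1 and 2. Ring B is cut at C5'–C6' (conjugate addition) and C2'–C3' (acyl substitution). This returns the two purchasable pieces 1 and 2 and places the risk of the route in its first step, where material is cheapest.

## Alternatives that were turned down

Alternative 1: enamine C-aroylation followed by closure of ring C.
- Disconnection: ring C is cut at C3–C4 and O1–C2. Ring B arrives as the finished chromene in the enamine 4-[(E)-2-[7-(methoxymethoxy)-2,2-dimethyl-2H-chromen-6-yl]ethenyl]morpholine (A2), and ring A as 2,4,6-triacetoxybenzoyl chloride (A3).
- Key step: the β-carbon of A2 is acylated by A3. K2CO3 in methanol then removes the acetates, and on acidification an ortho phenol adds to the aminomethylene carbon and expels the secondary amine, giving 2'-O-(methoxymethyl) Eriosemaone D (A1).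
- For: it is convergent, C2 comes with the enamine A2, no strong acid is used, and the chromene is present from the start, so no late oxidation is needed. On these points it is stronger than the chosen route.
- Against: the regiochemical problem is only moved into the synthesis of A2, whose linear chromene must be built on a resorcinol that prefers reaction at C3'. A2 is an enamine of an arylacetaldehyde and is fragile. A3 is hindered on both sides of the acyl group. The product A1 still needs acid to remove the acetal from an acid-sensitive chromene.
- Comparison: the chosen route gives up convergence and accepts a final oxidation, but it gets the linear fusion from constitution and starts from two bulk chemicals.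

Alternative 2: hydroarylation of a propargyl ether with a gold catalyst.
- Disconnection: the C5'–C4'' bond is cut on an intact isoflavone. The precursor is the tertiary propargyl ether 3-[2-hydroxy-4-(2-methylbut-3-yn-2-yloxy)phenyl]-5,7-bis(methoxymethoxy)-4H-chromen-4-one (A5), and the pyran is closed last.
- Key step: Ph3PAuNTf2 (monovalent gold) activates the terminal alkyne of A5, C5' of A5 attacks in a 6-endo-dig sense, and protodeauration gives 5,7-bis-O-(methoxymethyl) Eriosemaone D (A4).
- For: this is the shortest endgame. The chromene of A4 is formed directly at the right oxidation level under near-neutral conditions, and in A5 the carbon C5' is para to the 2'-hydroxyl and less hindered than C3'. In step economy it is clearly stronger than the chosen route.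
- Against: in A5, C3' is also ortho to the ether oxygen and is activated by two oxygens, so the linear or angular outcome rests on a steric preference in the key step. The tertiary propargylic ether of A5 can ionise at a Lewis-acidic metal, and its free 2'-OH and carbonyl can bind the catalyst. The product A4 again needs acid deprotection next to a chromene.
- Comparison: the chosen route is longer, but its ring fusion cannot come out wrong, because the pyran oxygen and the prenyl carbon are neighbours in 4 by construction, whereas A5 leaves that choice to the cyclisation.

Alternative 3: aryne annulation of a hydroxymethylene ester.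
- Disconnection: ring C is cut at O1–C8a and C4–C4a. Ring A comes from the aryne precursor 3,5-bis(methoxymethoxy)-2-(trimethylsilyl)phenyl trifluoromethanesulfonate (A8), and the rest from methyl 3-hydroxy-2-[7-(methoxymethoxy)-2,2-dimethyl-2H-chromen-6-yl]prop-2-enoate (A7).
- Key step: CsF releases the aryne from A8. The enolate oxygen of A7 adds at the aryne carbon remote from the alkoxy group, and the aryl anion formed next to that alkoxy group attacks the cis ester, giving 2',5,7-tris-O-(methoxymethyl) Eriosemaone D (A6).
- For: the union of A7 and A8 is convergent and runs under fluoride only, and the polarisation of a 3-alkoxyaryne gives the ring A regiochemistry. That is as good as the symmetric arene 9 of the chosen route.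
- Against: A8 needs several steps of selective protection, silylation and triflation. The enolate of A7 is ambident, and C-arylation followed by acyl migration competes with the desired O-arylation. The enol geometry must place the ester cis to the new O–aryl bond. A7 carries the same linear chromene problem as A2, and A6 needs three acid deprotections.
- Comparison: the chosen route uses no aryne, no silyl triflate and no acetal removal, at the price of a linear sequence.

Key step: step 1

Assumptions: 1,3,5-tris(benzyloxy)benzene (9) is taken as a purchasable compound. The 1,3-diones are drawn as diketo tautomers although they will be largely enolised.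

## Route

Step 1
Reactants: 1 6-methylhept-5-en-2-one; 2 dimethyl itaconate (dimethyl 2-methylidenebutanedioate)
Product: 4 methyl 2-[5-(3-methylbut-2-enyl)-2,4-dioxocyclohexyl]acetate (mixture of diastereomers), via Michael adduct keto diester 3 (not isolated)
Conditions: KOC(CH3)3 (2.2 equiv), THF, −10 °C, 1 first, then slow addition of 2, to rt; aq. HCl
Reagents that add atoms: none
Why: The alkoxide equilibrates the enolates of 1, and the more substituted enolate (C3 of the ketone) adds to the methylene carbon of 2, forming C5'–C6' and giving 3 after proton transfer. The methyl-side enolate of 3 then attacks the ester on the former acrylate α-carbon in a 6-exo-trig acyl substitution, forming C2'–C3', expelling methoxide and closing the carbocycle that becomes ring B. The closest known reaction type is the consecutive Michael–Claisen annulation of acetone and substituted acetones with acrylates to cyclohexane-1,3-diones. The product is deprotonated at once to its stabilised enolate, which consumes the second equivalent of base and pulls both equilibria forward. The new stereocentres at C1' and C5' are not controlled and equilibrate under the base; both disappear in step 3. The step needs conjugate addition from the methylene and acylation from the methyl: once the methylene has added, only the methyl can close a ring that keeps an acidic proton between its carbonyls, since the methyl would need a seven-membered ring to reach the other ester, and closure from the methine onto that ester gives a five-membered diketone with a quaternary carbon between the carbonyls, which the alkoxide reopens. Slow addition of 2 to the preformed enolate in the cold should keep conjugate addition ahead of base-induced migration of the double bond of 2.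

Step 2
Reactants: 4 methyl 2-[5-(3-methylbut-2-enyl)-2,4-dioxocyclohexyl]acetate
Product: 5 methyl 2-(2,2-dimethyl-7-oxo-3,4,4a,5,6,7-hexahydro-2H-chromen-6-yl)acetate (mixture of diastereomers)
Conditions: TsOH·H2O (10 mol%), toluene, 70 °C
Reagents that add atoms: none
Why: Acid-catalysed intramolecular hydroalkoxylation: protonation of the prenyl alkene gives the tertiary cation, which is captured by the enol oxygen on C4', as in the known cycloetherification of prenylated cyclohexane-1,3-diones. Only this oxygen can reach the cation through a six-membered ring, and capture by C3' would need a bridged transition state, so O-closure should dominate.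

Step 3
Reactants: 5 methyl 2-(2,2-dimethyl-7-oxo-3,4,4a,5,6,7-hexahydro-2H-chromen-6-yl)acetate
Product: 6 methyl 2-(7-hydroxy-2,2-dimethyl-3,4-dihydro-2H-chromen-6-yl)acetate
Conditions: 10% Pd/C, mesitylene, reflux, N2 sweep; then K2CO3 (cat.), MeOH, rt
Reagents that add atoms: none
Why: Catalytic dehydrogenation of a cyclohexenone to a phenol: loss of two hydrogen atoms across C1'–C6' gives a dienone that tautomerises to the arene and erases both stereocentres. Compound 5 has no alkene or benzyl ether that the released hydrogen could attack, and the brief carbonate/methanol treatment returns any material that lactonised in the heat to 6.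

Step 4
Reactants: 6 methyl 2-(7-hydroxy-2,2-dimethyl-3,4-dihydro-2H-chromen-6-yl)acetate
Product: 8 2-(7-benzyloxy-2,2-dimethyl-3,4-dihydro-2H-chromen-6-yl)acetic acid, via benzyl ether methyl ester 7 (not isolated)
Conditions: BnBr, K2CO3, DMF, 50 °C; then 2 M NaOH, MeOH, 50 °C; aq. HCl
Reagents that add atoms: benzyl bromide, BrCc1ccccc1; sodium hydroxide, [Na+].[OH-]
Why: Williamson etherification of the only free phenol, then saponification in the same flask. The benzyl ether stops the acid from lactonising onto the 2'-oxygen and keeps that oxygen away from the ketone made in step 5.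

Step 5
Reactants: 8 2-(7-benzyloxy-2,2-dimethyl-3,4-dihydro-2H-chromen-6-yl)acetic acid; 9 1,3,5-tris(benzyloxy)benzene
Product: 11 2-(7-benzyloxy-2,2-dimethyl-3,4-dihydro-2H-chromen-6-yl)-1-[2,4,6-tris(benzyloxy)phenyl]ethan-1-one, via mixed trifluoroacetic anhydride 10 (not isolated)
Conditions: (CF3CO)2O, CH2Cl2, 0 °C to rt
Reagents that add atoms: none
Why: Friedel–Crafts acylation of a 1,3,5-trialkoxybenzene by an acyl trifluoroacetate, forming C4–C4a. Compound 9 is symmetric and strongly nucleophilic, the ketone product is deactivated against a second acylation, and the absence of a Lewis acid spares the benzyl ethers and the chroman.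

Step 6
Reactants: 11 2-(7-benzyloxy-2,2-dimethyl-3,4-dihydro-2H-chromen-6-yl)-1-[2,4,6-tris(benzyloxy)phenyl]ethan-1-one
Product: 12 2-(7-hydroxy-2,2-dimethyl-3,4-dihydro-2H-chromen-6-yl)-1-(2,4,6-trihydroxyphenyl)ethan-1-one
Conditions: H2 (1 atm), 10% Pd/C, EtOAc–MeOH, rt
Reagents that add atoms: none
Why: Hydrogenolysis of four aryl benzyl ethers under neutral conditions. There is no alkene in 11, and the ketone, flanked by two ortho oxygens, should resist reduction.

Step 7
Reactants: 12 2-(7-hydroxy-2,2-dimethyl-3,4-dihydro-2H-chromen-6-yl)-1-(2,4,6-trihydroxyphenyl)ethan-1-one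
Product: 14 5,7-dihydroxy-3-(7-hydroxy-2,2-dimethyl-3,4-dihydro-2H-chromen-6-yl)-4H-chromen-4-one, via enaminone 13 (not isolated)
Conditions: Me2NCH(OMe)2 (3 equiv), THF, 60 °C; then 1 M HCl, MeOH, rt
Reagents that add atoms: N,N-dimethylformamide dimethyl acetal, COC(OC)N(C)C
Why: Standard isoflavone closure of a 2-hydroxydeoxybenzoin: the acetal condenses at the active methylene (C2–C3), and a ring A phenol adds to the aminomethylene carbon and expels dimethylamine (O1–C2) in a 6-endo addition–elimination. The 2'-hydroxyl could only close a five-membered ring by a 5-endo-trig path, so it should not compete.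

Step 8
Reactants: 14 5,7-dihydroxy-3-(7-hydroxy-2,2-dimethyl-3,4-dihydro-2H-chromen-6-yl)-4H-chromen-4-one
Product: 15 Eriosemaone D, 5,7-dihydroxy-3-(7-hydroxy-2,2-dimethyl-2H-chromen-6-yl)-4H-chromen-4-one
Conditions: DDQ (1.1 equiv), 1,4-dioxane, reflux
Reagents that add atoms: none
Why: Quinone dehydrogenation of a 2,2-dimethylchroman to the 2H-chromene, a known reaction of dihydropyrano flavonoids with free phenols. Hydride leaves C4'' to give a cation stabilised by the para 2'-oxygen and the ortho O1'', and loss of a proton from C3'' gives the alkene; the oxidant is held near one equivalent to protect the 2'-hydroxyisoflavone.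

## Compound list

1 | 6-methylhept-5-en-2-one | CC(=O)CCC=C(C)C | starting material
2 | dimethyl itaconate | COC(=O)CC(=C)C(=O)OC | starting material
3 | dimethyl 2-(2-acetyl-5-methylhex-4-en-1-yl)butanedioate (diastereomer mixture) | COC(=O)CC(CC(CC=C(C)C)C(C)=O)C(=O)OC | intermediate
4 | methyl 2-[5-(3-methylbut-2-enyl)-2,4-dioxocyclohexyl]acetate (diastereomer mixture) | COC(=O)CC1CC(CC=C(C)C)C(=O)CC1=O | intermediate
5 | methyl 2-(2,2-dimethyl-7-oxo-3,4,4a,5,6,7-hexahydro-2H-chromen-6-yl)acetate (diastereomer mixture) | COC(=O)CC1CC2CCC(C)(C)OC2=CC1=O | intermediate
6 | methyl 2-(7-hydroxy-2,2-dimethyl-3,4-dihydro-2H-chromen-6-yl)acetate | COC(=O)Cc1cc2CCC(C)(C)Oc2cc1O | intermediate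
7 | methyl 2-(7-benzyloxy-2,2-dimethyl-3,4-dihydro-2H-chromen-6-yl)acetate | COC(=O)Cc1cc2CCC(C)(C)Oc2cc1OCc1ccccc1 | intermediate
8 | 2-(7-benzyloxy-2,2-dimethyl-3,4-dihydro-2H-chromen-6-yl)acetic acid | OC(=O)Cc1cc2CCC(C)(C)Oc2cc1OCc1ccccc1 | intermediate
9 | 1,3,5-tris(benzyloxy)benzene | c1ccc(COc2cc(OCc3ccccc3)cc(OCc3ccccc3)c2)cc1 | starting material
10 | 2-(7-benzyloxy-2,2-dimethyl-3,4-dihydro-2H-chromen-6-yl)acetic trifluoroacetic anhydride | O=C(Cc1cc2CCC(C)(C)Oc2cc1OCc1ccccc1)OC(=O)C(F)(F)F | intermediate
11 | 2-(7-benzyloxy-2,2-dimethyl-3,4-dihydro-2H-chromen-6-yl)-1-[2,4,6-tris(benzyloxy)phenyl]ethan-1-one | O=C(Cc1cc2CCC(C)(C)Oc2cc1OCc1ccccc1)c1c(OCc2ccccc2)cc(OCc2ccccc2)cc1OCc1ccccc1 | intermediate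
12 | 2-(7-hydroxy-2,2-dimethyl-3,4-dihydro-2H-chromen-6-yl)-1-(2,4,6-trihydroxyphenyl)ethan-1-one | CC1(C)CCc2cc(CC(=O)c3c(O)cc(O)cc3O)c(O)cc2O1 | intermediate
13 | 3-(dimethylamino)-2-(7-hydroxy-2,2-dimethyl-3,4-dihydro-2H-chromen-6-yl)-1-(2,4,6-trihydroxyphenyl)prop-2-en-1-one | CN(C)C=C(C(=O)c1c(O)cc(O)cc1O)c1cc2CCC(C)(C)Oc2cc1O | intermediate
14 | 5,7-dihydroxy-3-(7-hydroxy-2,2-dimethyl-3,4-dihydro-2H-chromen-6-yl)-4H-chromen-4-one | CC1(C)CCc2cc(-c3coc4cc(O)cc(O)c4c3=O)c(O)cc2O1 | intermediate
15 | Eriosemaone D | CC1(C)C=Cc2cc(-c3coc4cc(O)cc(O)c4c3=O)c(O)cc2O1 | target

## Step count and risks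

Total step count: 8. Longest linear sequence: 8 (1 and 2 to 15).

Step 1 (key step). The most likely failure is migration of the double bond of 2 into conjugation with both esters under the alkoxide. Conjugate addition would then take place at the wrong carbon and the acetate arm would be lost. Conjugate addition from the methyl side of 1, which would end with the prenyl group between the two carbonyls, and oligomerisation of the acceptor are the other concerns. The fallback sets out from 2 and comes back at 5; it forms the same two bonds stepwise with a doubly activated donor that needs only a weak base. tert-Butyl acetoacetate is C-prenylated (prenyl bromide, K2CO3, acetone) to tert-butyl 2-acetyl-5-methylhex-4-enoate F1. F1 adds to 2 under catalytic K2CO3 to give 4-tert-butyl 1,2-dimethyl 4-acetyl-7-methyloct-6-ene-1,2,4-tricarboxylate F2. KOC(CH3)3 in THF then closes the ring from the acetyl methyl, the only enolisable ketone position, to give tert-butyl 5-(2-methoxy-2-oxoethyl)-1-(3-methylbut-2-enyl)-2,4-dioxocyclohexane-1-carboxylate F3. TsOH in warm toluene removes the tert-butyl ester, decarboxylates and closes the pyran in one operation, giving 5.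

Step 3. Hydrogen transfer between substrate molecules on the catalyst may over-reduce part of the material while the rest aromatises, and the hot ortho-hydroxyaryl acetate may lactonise. The fallback sets out from 5 and comes back at 6. Kinetic deprotonation at the α'-carbon (lithium diisopropylamide, THF, −78 °C) and trapping with PhSeCl should give methyl 2-[2,2-dimethyl-7-oxo-6-(phenylselanyl)-3,4,4a,5,6,7-hexahydro-2H-chromen-6-yl]acetate F4. Oxidation (H2O2, pyridine, CH2Cl2, 0 °C) and selenoxide elimination give a dienone that tautomerises to 6 below room temperature.

Step 5. The trifluoroacetic acid released may cleave or move benzyl groups, and the electron-rich ring of 8 may be acylated by a second molecule. The fallback sets out from 6 and comes back at 12, skipping all protection. Saponification (NaOH, aqueous MeOH, then acid) gives 2-(7-hydroxy-2,2-dimethyl-3,4-dihydro-2H-chromen-6-yl)acetic acid F5. F5 is heated with phloroglucinol in BF3·OEt2 (80 °C), the usual Lewis-acid acylation of phloroglucinol by arylacetic acids, to give 12 directly. This was not made the main route because the free 2'-hydroxyl can cyclise onto the ketone under hot acid.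

Step 7. The acetal may methylate phenolic oxygens, and the enaminone 13 may fail to close completely. The fallback sets out from 11 and comes back at 14; it adds the one-carbon unit before any phenol is free. Heating 11 with tert-butoxybis(dimethylamino)methane in toluene (90 °C) should give 2-(7-benzyloxy-2,2-dimethyl-3,4-dihydro-2H-chromen-6-yl)-3-(dimethylamino)-1-[2,4,6-tris(benzyloxy)phenyl]prop-2-en-1-one F6. Hydrogenolysis (H2, 10% Pd/C, EtOAc–MeOH) followed by dilute HCl frees the phenols, and the ring A phenol closes ring C to 14.

Step 8. Oxidative closure of the free 2'-hydroxyl onto C2 and over-oxidation of the electron-rich ring B may compete with the benzylic dehydrogenation. The fallback sets out from 14 and comes back at 15. Acetylation (Ac2O, pyridine, DMAP) gives 3-(7-acetoxy-2,2-dimethyl-3,4-dihydro-2H-chromen-6-yl)-4-oxo-4H-chromene-5,7-diyl diacetate F7, in which the 2'-oxygen can no longer cyclise. DDQ in refluxing dioxane then gives 3-(7-acetoxy-2,2-dimethyl-2H-chromen-6-yl)-4-oxo-4H-chromene-5,7-diyl diacetate F8. K2CO3 in MeOH at 0 °C removes the acetates to give 15.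

## Further compounds

F1 | step 1 | tert-butyl 2-acetyl-5-methylhex-4-enoate | CC(=O)C(CC=C(C)C)C(=O)OC(C)(C)C
F2 | step 1 | 4-tert-butyl 1,2-dimethyl 4-acetyl-7-methyloct-6-ene-1,2,4-tricarboxylate | COC(=O)CC(CC(CC=C(C)C)(C(C)=O)C(=O)OC(C)(C)C)C(=O)OC
F3 | step 1 | tert-butyl 5-(2-methoxy-2-oxoethyl)-1-(3-methylbut-2-enyl)-2,4-dioxocyclohexane-1-carboxylate | COC(=O)CC1CC(CC=C(C)C)(C(=O)OC(C)(C)C)C(=O)CC1=O
F4 | step 3 | methyl 2-[2,2-dimethyl-7-oxo-6-(phenylselanyl)-3,4,4a,5,6,7-hexahydro-2H-chromen-6-yl]acetate | COC(=O)CC1([Se]c2ccccc2)CC2CCC(C)(C)OC2=CC1=O
F5 | step 5 | 2-(7-hydroxy-2,2-dimethyl-3,4-dihydro-2H-chromen-6-yl)acetic acid | OC(=O)Cc1cc2CCC(C)(C)Oc2cc1O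
F6 | step 7 | 2-(7-benzyloxy-2,2-dimethyl-3,4-dihydro-2H-chromen-6-yl)-3-(dimethylamino)-1-[2,4,6-tris(benzyloxy)phenyl]prop-2-en-1-one | CN(C)C=C(C(=O)c1c(OCc2ccccc2)cc(OCc2ccccc2)cc1OCc1ccccc1)c1cc2CCC(C)(C)Oc2cc1OCc1ccccc1
F7 | step 8 | 3-(7-acetoxy-2,2-dimethyl-3,4-dihydro-2H-chromen-6-yl)-4-oxo-4H-chromene-5,7-diyl diacetate | CC(=O)Oc1cc2OC(C)(C)CCc2cc1-c1coc2cc(OC(C)=O)cc(OC(C)=O)c2c1=O
F8 | step 8 | 3-(7-acetoxy-2,2-dimethyl-2H-chromen-6-yl)-4-oxo-4H-chromene-5,7-diyl diacetate | CC(=O)Oc1cc2OC(C)(C)C=Cc2cc1-c1coc2cc(OC(C)=O)cc(OC(C)=O)c2c1=O
A1 | alternative 1 | 2'-O-(methoxymethyl) Eriosemaone D | COCOc1cc2OC(C)(C)C=Cc2cc1-c1coc2cc(O)cc(O)c2c1=O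
A2 | alternative 1 | 4-[(E)-2-[7-(methoxymethoxy)-2,2-dimethyl-2H-chromen-6-yl]ethenyl]morpholine | COCOc1cc2OC(C)(C)C=Cc2cc1/C=C/N1CCOCC1
A3 | alternative 1 | 2,4,6-triacetoxybenzoyl chloride | CC(=O)Oc1cc(OC(C)=O)c(C(Cl)=O)c(OC(C)=O)c1
A4 | alternative 2 | 5,7-bis-O-(methoxymethyl) Eriosemaone D | CC1(C)C=Cc2cc(-c3coc4cc(OCOC)cc(OCOC)c4c3=O)c(O)cc2O1
A5 | alternative 2 | 3-[2-hydroxy-4-(2-methylbut-3-yn-2-yloxy)phenyl]-5,7-bis(methoxymethoxy)-4H-chromen-4-one | C#CC(C)(C)Oc1ccc(-c2coc3cc(OCOC)cc(OCOC)c3c2=O)c(O)c1
A6 | alternative 3 | 2',5,7-tris-O-(methoxymethyl) Eriosemaone D | COCOc1cc2OC(C)(C)C=Cc2cc1-c1coc2cc(OCOC)cc(OCOC)c2c1=O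
A7 | alternative 3 | methyl 3-hydroxy-2-[7-(methoxymethoxy)-2,2-dimethyl-2H-chromen-6-yl]prop-2-enoate | COCOc1cc2OC(C)(C)C=Cc2cc1C(=CO)C(=O)OC
A8 | alternative 3 | 3,5-bis(methoxymethoxy)-2-(trimethylsilyl)phenyl trifluoromethanesulfonate | COCOc1cc(OCOC)c([Si](C)(C)C)c(OS(=O)(=O)C(F)(F)F)c1
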